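**Plan**
Retrosynthesis: the polyene is cut at C11=C12 and C11'=C12' (twofold Wittig olefination of a central C10 dialdehyde by a C15 phosphonium salt), then at C9–C10 (vinyl addition to (R)-α-ionone); the C7–C9 enone is traced back to a but-2-ynyl carbinol, the ring–chain bond C6–C7 is cut, and the ring is opened to isobutyraldehyde and ethyl vinyl ketone.
Forward: the six-membered ring is built first by annulation (the only ring-forming event), the chain is attached at C6 and grown from C13 to C15, two C15 units are joined to the C10 unit, and a thermal isomerisation delivers the all-E polyene.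
Enabling feature: in each end ring, C6 is a CH carbon held between the gem-dimethyl carbon C1, the methyl-bearing alkene carbon C5 (of C4=C5) and chain carbon C7. C6–C5–C4 is an allyl unit, so an oxygen on C4 of the isomeric C5=C6 alkene can be exchanged for the C6–C7 bond while the alkene moves to C4=C5.
Stereochemistry: the only stereocentres, C6 and C6' (both R), come from a CBS reduction that sets an S carbinol at the future C4; its configuration is passed suprafacially to C6 in the sigmatropic step. The chain alkenes are E by thermodynamic control.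

Key step: step 4

Assumption: carotenoid numbering is used for ring and chain atoms throughout; (2E,4E,6E)-2,7-dimethylocta-2,4,6-trienedial and CH2=CHMgBr solution are taken as purchasable.

**Step 1**
Reactants: 1 isobutyraldehyde; 2 ethyl vinyl ketone
Product: 5 2,4,4-trimethylcyclohex-2-en-1-one, via keto aldehyde 2,2-dimethyl-5-oxoheptanal 3 (not isolated), via aldol 3-hydroxy-2,4,4-trimethylcyclohexan-1-one 4 (not isolated)
Conditions: H2SO4 (cat.), neat, 45–50 °C; then toluene, reflux, Dean–Stark
Reagents that add atoms: none
Why: Acid-catalysed Michael addition of the aldehyde enol to the vinyl ketone followed by intramolecular aldol condensation (Robinson-type annulation); the quaternary aldehyde α-carbon leaves a single aldol mode, so one enone regioisomer should form.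

**Step 2**
Reactants: 5 2,4,4-trimethylcyclohex-2-en-1-one
Product: 6 (1S)-2,4,4-trimethylcyclohex-2-en-1-ol
Conditions: (R)-2-methyl-CBS-oxazaborolidine (10 mol %), BH3·SMe2, THF, −20 °C; MeOH quench, aqueous work-up
Reagents that add atoms: none
Why: Corey–Bakshi–Shibata reduction, in which the methyl-bearing alkene carbon acts as the large group and the ring CH2 as the small one, so the R catalyst should deliver hydride to the face that gives the S allylic alcohol by 1,2-reduction.

**Step 3**
Reactants: 6 (1S)-2,4,4-trimethylcyclohex-2-en-1-ol; 7 1-bromobut-2-yne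
Product: 8 (S)-2,4,4-trimethylcyclohex-2-en-1-yl but-2-yn-1-yl ether
Conditions: NaH, THF/DMF, 0 °C to rt
Reagents that add atoms: none
Why: Williamson ether synthesis of the sodium alkoxide with a reactive propargylic bromide; the bond to the carbinol carbon is not touched, so the S configuration is kept.

**Step 4**
Reactants: 8 (S)-2,4,4-trimethylcyclohex-2-en-1-yl but-2-yn-1-yl ether
Product: 10 1-[(1R)-2,6,6-trimethylcyclohex-2-en-1-yl]but-2-yn-1-ol (both carbinol epimers), via lithio ether 9 (not isolated)
Conditions: n-BuLi, THF, −78 °C, slowly to −30 °C; then H2O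
Reagents that add atoms: none
Why: n-BuLi removes the propargylic proton next to oxygen to give lithio ether 9, whose carbanion adds to the alkene CH next to the gem-dimethyl carbon (future C6) through a five-membered envelope transition state while the C4–O bond breaks and the alkene moves to C4=C5; this is a [2,3]-Wittig rearrangement of an allyl propargyl ether. No ring is closed; one C–C bond (C6–C7) and the C6 stereocentre are formed. The C6 configuration is controlled by the S carbinol centre: the C–O bond must stand pseudoaxial to overlap with the alkene, so the new bond forms on the face that oxygen leaves (suprafacial 1,3-transfer), which corresponds to R at C6. In that conformer the pseudoaxial methyl of the gem-dimethyl group lies on the opposite face, so the reacting face carries only the pseudoequatorial methyl. The step needs the [2,3] shift to win over the [1,2] shift and needs bond formation at a neopentyl carbon; low temperature, the alkyne-stabilised anion and intramolecular delivery should secure both. The C7 carbinol centre forms without control and is removed in step 5.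

**Step 5**
Reactants: 10 1-[(1R)-2,6,6-trimethylcyclohex-2-en-1-yl]but-2-yn-1-ol
Product: 11 (R)-α-ionone [(3E)-4-[(1R)-2,6,6-trimethylcyclohex-2-en-1-yl]but-3-en-2-one]
Conditions: ReOCl3(OPPh3)(SMe2) (5 mol %, pentavalent rhenium oxo complex), DME, 80 °C
Reagents that add atoms: none
Why: Meyer–Schuster rearrangement under oxo-metal catalysis (1,3-shift of the hydroxyl through the metal ester, then tautomerisation of the allenol), which is neutral and so should spare the C4=C5 alkene and the C6–H; both carbinol epimers converge on the thermodynamically preferred E-enone.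

**Step 6**
Reactants: 11 (R)-α-ionone; 12 vinylmagnesium bromide
Product: 13 (1E)-3-methyl-1-[(1R)-2,6,6-trimethylcyclohex-2-en-1-yl]penta-1,4-dien-3-ol (vinyl-α-ionol as both C9 epimers)
Conditions: CH2=CHMgBr, THF, −30 to 0 °C; then aq. NH4Cl
Reagents that add atoms: none
Why: 1,2-addition of a vinyl Grignard reagent to the enone carbonyl, the standard entry from ionones to vinyl ionols; the new tertiary carbinol centre forms unselectively and is destroyed in step 7.

**Step 7**
Reactants: 13 vinyl-α-ionol
Product: 14 [(2E,4E)-3-methyl-5-[(1R)-2,6,6-trimethylcyclohex-2-en-1-yl]penta-2,4-dien-1-yl]triphenylphosphonium bromide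
Conditions: PPh3·HBr, MeOH, 0 °C to rt; crystallisation
Reagents that add atoms: triphenylphosphine hydrobromide, Br.c1ccc(cc1)P(c1ccccc1)c1ccccc1
Why: Ionisation of the tertiary bis-allylic alcohol to a delocalised pentadienyl cation and capture by PPh3 at the unhindered terminal carbon (SN1'-type allylic transposition), the usual way to C15 Wittig salts; the 9E isomer should predominate and be purified by crystallisation.

**Step 8**
Reactants: 14 C15 phosphonium bromide (two equivalents); 15 (2E,4E,6E)-2,7-dimethylocta-2,4,6-trienedial
Product: 18 (6R,6'R)-ε,ε-carotene (mixture of E and Z isomers at the two newly formed alkenes), via C15 ylide 16 (not isolated), via C25 apo-aldehyde 17 (not isolated)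
Conditions: 1,2-epoxybutane, EtOH, reflux, Ar, dark
Reagents that add atoms: none
Why: Twofold Wittig olefination of the dialdehyde by the semi-stabilised allylic ylide, generated under neutral conditions as the epoxide takes up HBr, so no strong base is present that could remove the C6–H; it forms C11=C12 and C11'=C12'.

**Step 9**
Reactants: 18 (6R,6'R)-ε,ε-carotene (mixture of E and Z isomers at the two newly formed alkenes)
Product: 19 (6R,6'R)-ε,ε-carotene (all-E)
Conditions: heptane, reflux, Ar, dark; crystallisation on cooling
Reagents that add atoms: none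
Why: Thermal Z-to-E isomerisation of the hindered Z alkenes next to the C13 and C13' methyl groups, drawn forward by crystallisation of the least soluble all-E isomer; nothing is added or lost and the C6 centres take no part.

**Compound list**
1 | isobutyraldehyde (2-methylpropanal) | CC(C)C=O | starting material
2 | ethyl vinyl ketone (pent-1-en-3-one) | CCC(=O)C=C | starting material
3 | 2,2-dimethyl-5-oxoheptanal | CCC(=O)CCC(C)(C)C=O | intermediate
4 | 3-hydroxy-2,4,4-trimethylcyclohexan-1-one (diastereomer mixture) | CC1C(O)C(C)(C)CCC1=O | intermediate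
5 | 2,4,4-trimethylcyclohex-2-en-1-one | CC1=CC(C)(C)CCC1=O | intermediate
6 | (1S)-2,4,4-trimethylcyclohex-2-en-1-ol | O[C@H]1CCC(C)(C)C=C1C | intermediate
7 | 1-bromobut-2-yne | CC#CCBr | starting material
8 | (S)-2,4,4-trimethylcyclohex-2-en-1-yl but-2-yn-1-yl ether | CC#CCO[C@H]1CCC(C)(C)C=C1C | intermediate
9 | (S)-2,4,4-trimethylcyclohex-2-en-1-yl 1-lithiobut-2-yn-1-yl ether | [Li]C(C#CC)O[C@H]1CCC(C)(C)C=C1C | intermediate
10 | 1-[(1R)-2,6,6-trimethylcyclohex-2-en-1-yl]but-2-yn-1-ol (carbinol epimers) | CC#CC(O)[C@H]1C(C)=CCCC1(C)C | intermediate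
11 | (R)-α-ionone, (3E)-4-[(1R)-2,6,6-trimethylcyclohex-2-en-1-yl]but-3-en-2-one | CC(=O)/C=C/[C@H]1C(C)=CCCC1(C)C | intermediate
12 | vinylmagnesium bromide | C=C[Mg]Br | starting material
13 | (1E)-3-methyl-1-[(1R)-2,6,6-trimethylcyclohex-2-en-1-yl]penta-1,4-dien-3-ol (C9 epimers) | C=CC(C)(O)/C=C/[C@H]1C(C)=CCCC1(C)C | intermediate
14 | [(2E,4E)-3-methyl-5-[(1R)-2,6,6-trimethylcyclohex-2-en-1-yl]penta-2,4-dien-1-yl]triphenylphosphonium bromide | CC1=CCCC(C)(C)[C@H]1/C=C/C(C)=C/C[P+](c1ccccc1)(c1ccccc1)c1ccccc1.[Br-] | intermediate
15 | (2E,4E,6E)-2,7-dimethylocta-2,4,6-trienedial | O=C/C(C)=C/C=C/C=C(C)/C=O | starting material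
16 | C15 ylide, [(2E,4E)-3-methyl-5-[(1R)-2,6,6-trimethylcyclohex-2-en-1-yl]penta-2,4-dien-1-ylidene]triphenylphosphorane | CC1=CCCC(C)(C)[C@H]1/C=C/C(C)=C/C=P(c1ccccc1)(c1ccccc1)c1ccccc1 | intermediate
17 | (2E,4E,6E,10E,12E)-2,7,11-trimethyl-13-[(1R)-2,6,6-trimethylcyclohex-2-en-1-yl]trideca-2,4,6,8,10,12-hexaenal, 8E/8Z mixture (C25 apo-aldehyde) | CC1=CCCC(C)(C)[C@H]1/C=C/C(C)=C/C=CC(/C)=C/C=C/C=C(C)/C=O | intermediate
18 | (6R,6'R)-ε,ε-carotene (mixture of E and Z isomers at the two newly formed alkenes, C11=C12 and C11'=C12') | CC1=CCCC(C)(C)[C@H]1/C=C/C(C)=C/C=CC(/C)=C/C=C/C=C(\C)C=C/C=C(C)/C=C/[C@H]1C(C)=CCCC1(C)C | intermediate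
19 | (6R,6'R)-ε,ε-carotene (all-E) | CC1=CCCC(C)(C)[C@H]1/C=C/C(C)=C/C=C/C(C)=C/C=C/C=C(C)/C=C/C=C(C)/C=C/[C@H]1C(C)=CCCC1(C)C | target

**Step count**
Total: 9 steps. Longest linear sequence: 9 steps (1 and 2 to 19); compounds 7, 12 and 15 enter as purchased materials.

**Steps most likely to fail**

Step 4. The sigmatropic shift may be slowed by crowding at the neopentyl terminus, so that the [1,2] shift, or unproductive deprotonation at the alkyne methyl, takes over. Fallback, from 6 back to 10: the alcohol 6 is alkylated with Bu3SnCH2I (KH, THF) to give tributyl{[(1S)-2,4,4-trimethylcyclohex-2-en-1-yl]oxymethyl}stannane F1. Tin–lithium exchange with n-BuLi at −78 °C triggers the Still variant of the [2,3]-Wittig rearrangement, in which the unstabilised primary carbanion rearranges fast even at hindered termini. With the same suprafacial transfer this should give [(1R)-2,6,6-trimethylcyclohex-2-en-1-yl]methanol F2. Buffered oxidation with Dess–Martin periodinane (NaHCO3, CH2Cl2, 0 °C) gives (1R)-2,6,6-trimethylcyclohex-2-ene-1-carbaldehyde F3, which is used cold and at once because its C6–H is labile. Addition of CH3C≡CMgBr in THF at −78 °C returns to 10.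

Step 5. The secondary carbinol may dehydrate toward the conjugated enyne through loss of the C6–H, or the ring alkene may migrate; either process erases the C6 centre. Fallback, from 10 back to 11: acetylation (Ac2O, DMAP, Et3N) gives 1-[(1R)-2,6,6-trimethylcyclohex-2-en-1-yl]but-2-yn-1-yl acetate F4. A [3,3] acyloxy shift catalysed by AgBF4 in CH2Cl2 leads to 4-[(1R)-2,6,6-trimethylcyclohex-2-en-1-yl]buta-2,3-dien-2-yl acetate F5. Mild methanolysis (K2CO3, MeOH, 0 °C) releases the enol, which should tautomerise to the E-enone 11.

Step 2. Facial discrimination in the hydride transfer may be insufficient; the minor enantiomer would be carried through and appear after step 8 as the meso (6R,6'S) diastereomer. Fallback, from 5 back to 6: Luche reduction (NaBH4, CeCl3·7H2O, MeOH, 0 °C) gives racemic 2,4,4-trimethylcyclohex-2-en-1-ol F6. Kinetic resolution with Candida antarctica lipase B and vinyl acetate should acylate the R enantiomer to (1R)-2,4,4-trimethylcyclohex-2-en-1-yl acetate F7 and leave the S alcohol 6, which is separated by chromatography.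

**Further compounds**
F1 | step 4 | tributyl{[(1S)-2,4,4-trimethylcyclohex-2-en-1-yl]oxymethyl}stannane | CCCC[Sn](CCCC)(CCCC)CO[C@H]1CCC(C)(C)C=C1C
F2 | step 4 | [(1R)-2,6,6-trimethylcyclohex-2-en-1-yl]methanol | OC[C@H]1C(C)=CCCC1(C)C
F3 | step 4 | (1R)-2,6,6-trimethylcyclohex-2-ene-1-carbaldehyde | O=C[C@H]1C(C)=CCCC1(C)C
F4 | step 5 | 1-[(1R)-2,6,6-trimethylcyclohex-2-en-1-yl]but-2-yn-1-yl acetate (carbinol epimers) | CC#CC(OC(C)=O)[C@H]1C(C)=CCCC1(C)C
F5 | step 5 | 4-[(1R)-2,6,6-trimethylcyclohex-2-en-1-yl]buta-2,3-dien-2-yl acetate (allene epimers) | CC(OC(C)=O)=C=C[C@H]1C(C)=CCCC1(C)C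
F6 | step 2 | racemic 2,4,4-trimethylcyclohex-2-en-1-ol | CC1=CC(C)(C)CCC1O
F7 | step 2 | (1R)-2,4,4-trimethylcyclohex-2-en-1-yl acetate | CC(=O)O[C@@H]1CCC(C)(C)C=C1C
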